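## Retrosynthetic overview
1. Ring A–CH2–ring B bond: 3-prenylphloracetophenone captures a ring B methylene quinone methide (conjugate addition, formally a hetero-Diels–Alder reaction). The quinone methide comes from dehydrogenating a ring B C-methyl group.
2. Ring B prenyl group: made from an (E)-crotyl group by cross metathesis with 2-methylbut-2-ene.
3. Quaternary stereocentre (key bond): dearomative aromatic Claisen [3,3] shift of the (R)-but-3-en-2-yl ether of C2-symmetric 3,5-dimethylphloracetophenone, with chair-type C–O to C–C chirality transfer.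
4. Chiral ether: Mitsunobu inversion of (S)-but-3-en-2-ol, which is made from cheap (S)-propylene oxide by one-carbon ylide homologation.
5. Ring order: no carbocycle is built, because both six-membered rings are bought as phloracetophenones. Ring B is dearomatised first (Claisen), ring A is prenylated separately, and the two are joined last.

Assumption: 2,4,6-trihydroxy-3,5-dimethylacetophenone is bought as a catalogue compound, and all β-triketone enols are drawn in the tautomer of the target SMILES.

## Route

Step 1
Reactants: 1 (S)-propylene oxide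
Product: 3 (S)-but-3-en-2-ol, via sulfonium alkoxide betaine 2 (not isolated)
Conditions: Me3S+ I− (3 equiv), n-BuLi (2.9 equiv), THF, −10 °C to rt; H2O quench; fractional distillation (bp 97 °C)
Reagents that add atoms: trimethylsulfonium iodide, C[S+](C)C.[I-]
Why: This is the epoxide-to-allylic-alcohol one-carbon homologation with excess Corey–Chaykovsky sulfonium ylide, in which the ylide opens 1 at the unsubstituted carbon and a second equivalent triggers loss of dimethyl sulfide from betaine 2, so the bought C–O stereocentre is never touched and stays (S).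

Step 2
Reactants: 3 (S)-but-3-en-2-ol; 4 2,4,6-trihydroxy-3,5-dimethylacetophenone
Product: 5 1-{4-[(2R)-but-3-en-2-yloxy]-2,6-dihydroxy-3,5-dimethylphenyl}ethan-1-one
Conditions: PPh3 (1.3 equiv), DIAD (1.3 equiv), THF (about 1 M), 0 °C to rt, sonication
Reagents that add atoms: none
Why: In this Mitsunobu etherification the para-hydroxyl is the only non-chelated and the most acidic OH of 4, and it displaces the activated secondary alcohol by SN2 with inversion, turning (S)-3 into the (R)-ether.

Step 3
Reactants: 5 1-{4-[(2R)-but-3-en-2-yloxy]-2,6-dihydroxy-3,5-dimethylphenyl}ethan-1-one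
Product: 6 (4R)-2-acetyl-4-[(2E)-but-2-en-1-yl]-3,5-dihydroxy-4,6-dimethylcyclohexa-2,5-dien-1-one
Conditions: degassed o-xylene (0.05 M), BHT (cat.), 140 °C, sealed tube, 8–16 h
Reagents that add atoms: none
Why: This dearomative aromatic Claisen rearrangement is a suprafacial [3,3]-sigmatropic shift through a chair transition state with the carbinol methyl equatorial, which relays the (R) C–O centre into the (4R) quaternary carbon and an E-alkene; the two ortho carbons are homotopic (C2 axis through C1 and C4) so either gives the same enantiomer, the para carbon is blocked by acetyl, and the product is held as a doubly hydrogen-bonded β-triketone enol instead of reverting.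

Step 4
Reactants: 6 (4R)-2-acetyl-4-[(2E)-but-2-en-1-yl]-3,5-dihydroxy-4,6-dimethylcyclohexa-2,5-dien-1-one
Product: 7 (4R)-2-acetyl-3,5-dihydroxy-4,6-dimethyl-4-(3-methylbut-2-en-1-yl)cyclohexa-2,5-dien-1-one
Conditions: 2-methylbut-2-ene (large excess, co-solvent), second-generation Hoveyda–Grubbs catalyst (5 mol %), CH2Cl2, 40 °C, sealed tube
Reagents that add atoms: 2-methylbut-2-ene, CC=C(C)C
Why: In this olefin cross metathesis the unhindered 1,2-disubstituted crotyl alkene exchanges its ethylidene end for the isopropylidene of 2-methylbut-2-ene, the trisubstituted prenyl product is metathesis-inert, but-2-ene escapes, and the quaternary centre is not involved.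

Step 5
Reactants: 8 2,4,6-trihydroxyacetophenone (phloracetophenone)
Product: 9 1-[2,4,6-trihydroxy-3-(3-methylbut-2-en-1-yl)phenyl]ethan-1-one (3-prenylphloracetophenone)
Conditions: prenyl bromide (1.0 equiv), KOH (1.0 equiv), H2O, 0 °C to rt
Reagents that add atoms: prenyl bromide (1-bromo-3-methylbut-2-ene), CC(C)=CCBr
Why: This is C-selective alkylation of the ambident phloroglucinol phenolate in water, where hydrogen bonding shields oxygen, and it gives the known mono-C-prenyl compound after rearomatising tautomerisation without creating a stereocentre.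

Step 6
Reactants: 7 (4R)-2-acetyl-3,5-dihydroxy-4,6-dimethyl-4-(3-methylbut-2-en-1-yl)cyclohexa-2,5-dien-1-one; 9 3-prenylphloracetophenone (2 equiv)
Product: 11 (4R)-2-acetyl-6-{[3-acetyl-2,4,6-trihydroxy-5-(3-methylbut-2-en-1-yl)phenyl]methyl}-3,5-dihydroxy-4-methyl-4-(3-methylbut-2-en-1-yl)cyclohexa-2,5-dien-1-one (target CNP0192978.1), via methylene quinone methide 10 (not isolated)
Conditions: Ag2O (1.1 equiv), TEMPO (1.0 equiv, regenerated by Ag2O), THF, 0 °C to rt, dark; excess 9 recovered
Reagents that add atoms: none
Why: Oxidative dehydrogenation of the 2-methyl-1,3-dione enol of 7 (Ag2O/TEMPO conditions known for dearomatised acylphloroglucinols carrying a C(Me)(prenyl) centre) gives hetero-diene 10, which is captured at the only free ring carbon of 9 by vinylogous Michael addition (formal hetero-Diels–Alder reaction then ring opening) and rearomatisation, with the quaternary centre as a spectator.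

## Compound list
1 | (S)-propylene oxide | C[C@H]1CO1 | starting material
2 | [(3S)-3-oxidobutyl]dimethylsulfonium (sulfonium alkoxide betaine) | C[C@H]([O-])CC[S+](C)C | intermediate
3 | (S)-but-3-en-2-ol | C=C[C@H](C)O | intermediate
4 | 2,4,6-trihydroxy-3,5-dimethylacetophenone | CC(=O)c1c(O)c(C)c(O)c(C)c1O | starting material
5 | 1-{4-[(2R)-but-3-en-2-yloxy]-2,6-dihydroxy-3,5-dimethylphenyl}ethan-1-one | C=C[C@@H](C)Oc1c(C)c(O)c(C(C)=O)c(O)c1C | intermediate
6 | (4R)-2-acetyl-4-[(2E)-but-2-en-1-yl]-3,5-dihydroxy-4,6-dimethylcyclohexa-2,5-dien-1-one | CC(=O)C1=C(O)[C@](C)(C/C=C/C)C(O)=C(C)C1=O | intermediate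
7 | (4R)-2-acetyl-3,5-dihydroxy-4,6-dimethyl-4-(3-methylbut-2-en-1-yl)cyclohexa-2,5-dien-1-one | CC(=O)C1=C(O)[C@](C)(CC=C(C)C)C(O)=C(C)C1=O | intermediate
8 | 2,4,6-trihydroxyacetophenone | CC(=O)c1c(O)cc(O)cc1O | starting material
9 | 1-[2,4,6-trihydroxy-3-(3-methylbut-2-en-1-yl)phenyl]ethan-1-one | CC(=O)c1c(O)cc(O)c(CC=C(C)C)c1O | intermediate
10 | (4S)-2-acetyl-3-hydroxy-4-methyl-6-methylidene-4-(3-methylbut-2-en-1-yl)cyclohex-2-ene-1,5-dione (same spatial arrangement as 7; the descriptor changes only because the CIP priorities change) | CC(=O)C1=C(O)[C@](C)(CC=C(C)C)C(=O)C(=C)C1=O | intermediate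
11 | (4R)-2-acetyl-6-{[3-acetyl-2,4,6-trihydroxy-5-(3-methylbut-2-en-1-yl)phenyl]methyl}-3,5-dihydroxy-4-methyl-4-(3-methylbut-2-en-1-yl)cyclohexa-2,5-dien-1-one | CC(=O)C1=C(O)[C@](C)(CC=C(C)C)C(O)=C(Cc2c(O)c(CC=C(C)C)c(O)c(C(C)=O)c2O)C1=O | target

## Counts and risks
Total step count: 6.
Longest linear sequence: 5 (steps 1, 2, 3, 4 and 6).

**Risk 1, step 6.**
- What can go wrong: the oxidant may attack the electron-rich, prenylated phenol 9. It may also over-oxidise the new diarylmethane-type CH2 of 11.
- Fallback principle: it separates oxidation from C–C bond formation. It sets out from 7 and comes back at 11.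
- Sequence: 7 is oxidised with Ag2O/TEMPO in THF in the presence of morpholine only. Quinone methide 10 is then stored as the bench-stable morpholine Mannich base F6.
- Coupling: after the silver residues are removed, F6 is heated with 9 in 1,4-dioxane at 100 °C. Retro-Mannich release of 10 and C-addition of 9 follow, which is the classical Mannich-base route to unsymmetrical methylene-bridged phloroglucinols. Compound 9 never meets an oxidant.

**Risk 2, step 2.**
- What can go wrong: the para-hydroxyl of 4 sits between two methyl groups, so the Mitsunobu reaction may be slow. It may also leak into SN2' (achiral crotyl ether).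
- Fallback principle: it replaces the redox condensation by the enantiospecific, branched-selective rhodium-catalysed allylic etherification. That reaction runs with net retention and suits ortho-disubstituted phenols. It sets out from 4 and comes back at 5.
- Sequence: bought (R)-propylene oxide is homologated with the protocol of step 1 through the enantiomeric sulfonium alkoxide betaine F1 to (R)-but-3-en-2-ol F2. ClCO2Me/pyridine then gives methyl (R)-but-3-en-2-yl carbonate F3.
- Etherification: the monosodium phenoxide of 4 (NaN(SiMe3)2, 1 equiv, deprotonating the most acidic para-OH) reacts with F3 under RhCl(PPh3)3 (10 mol %)/P(OMe)3 in THF at 0 °C to rt to give 5.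

**Risk 3, step 3.**
- What can go wrong: the acidic phenols of 5 may ionise the secondary allylic ether at 140 °C, causing loss of butadiene and erosion of chirality transfer. Any Z-alkene also carries the opposite configuration into 7.
- Fallback principle: it removes the internal acid by running the [3,3] shift on a protected substrate. It sets out from 5 and comes back at 6.
- Sequence: TBSOTf/2,6-lutidine in CH2Cl2 gives the bis-TBS ether F4. Heating F4 in o-xylene at 140–160 °C gives the silylated cyclohexa-2,4-dienone F5 by the same chair-controlled shift. HF·pyridine in THF at 0 °C then unmasks 6.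

Further compounds
F1 | step 2 | [(3R)-3-oxidobutyl]dimethylsulfonium (enantiomeric sulfonium alkoxide betaine) | C[C@@H]([O-])CC[S+](C)C
F2 | step 2 | (R)-but-3-en-2-ol | C=C[C@@H](C)O
F3 | step 2 | methyl (2R)-but-3-en-2-yl carbonate | C=C[C@@H](C)OC(=O)OC
F4 | step 3 | 1-{4-[(2R)-but-3-en-2-yloxy]-2,6-bis[(tert-butyldimethylsilyl)oxy]-3,5-dimethylphenyl}ethan-1-one | C=C[C@@H](C)Oc1c(C)c(O[Si](C)(C)C(C)(C)C)c(C(C)=O)c(O[Si](C)(C)C(C)(C)C)c1C
F5 | step 3 | (6S)-4-acetyl-6-[(2E)-but-2-en-1-yl]-3,5-bis[(tert-butyldimethylsilyl)oxy]-2,6-dimethylcyclohexa-2,4-dien-1-one | CC(=O)C1=C(O[Si](C)(C)C(C)(C)C)[C@](C)(C/C=C/C)C(=O)C(C)=C1O[Si](C)(C)C(C)(C)C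
F6 | step 6 | (4R)-2-acetyl-3,5-dihydroxy-4-methyl-4-(3-methylbut-2-en-1-yl)-6-(morpholin-4-ylmethyl)cyclohexa-2,5-dien-1-one | CC(=O)C1=C(O)[C@](C)(CC=C(C)C)C(O)=C(CN2CCOCC2)C1=O
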